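- Late in Friday's run, at 10.0 h, X reads 42% and Q 26%, so the balance of X, the limiting reagent (charged at 0.090 M, less than the 0.135 M of G), puts 32.0% in forms not read.

common to all: X 0.090 M; G 0.135 M

| run | remark | time | volume of the second phase over the first |
|---|---|---|---|
| Friday's | the very flask that is asked about, followed so far |  |  |
| flask |  | 20 h | 1.0 |

- Friday's (time / h: Q / %, X / %): 1.33: 5, 68; 3.00: 10, 54; 4.00: 13, 50; 6.00: 19, 46; 8.00: 23, 41; 10.0: 26, 42

(standard deviation of a reading: 1.5 percentage points)

- in the second phase: G; everything else is in the first
- charges count per volume of the first phase; a concentration in a rate is the amount of a species over the volume of its own phase; every rate counts per litre of the first phase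
- steps that have been proposed: D <-> G; X + D -> Q; D -> Z; Q <-> J; X <-> L
- the earlier runs hold the two phases in the same ratio of volumes as the flask asked about

- the Q standing at 20 h, as a percentage of the X charged
- the change that raises the amount of Q at 20 h, in percent of the X charged most ("none" if none brings more than 2 percentage points) (theta / alpha / none)
- amount of Q at 20 h, in percent of the X charged, after theta

- theta: doubling the amount of G, all else as stated
- alpha: doubling the transfer coefficient of G, all else as stated

- I count as unturned whatever is not yet Q, and I define the turning constant as the logarithm of charged over unturned X, divided by the time: a pseudo-first-order constant, 0.0301 h⁻¹ from the last reading of Friday's run.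
- My first way holds that constant for 20 h and gives 45.2% of Q in this flask.
- My second way draws a straight line through the same last reading and gives 52.0%, which is more.
- The line is the one that cheats for Q, because it keeps the pace fixed, whereas Q gains 8 percentage points from 1.33 h to 4.00 h and then 7 points over the longer span from 6.00 h to 10.0 h, a pace lower, though each reading scatters by 1.5 points.
- I commit to 45.2%.
- I read the constant as G shared over the X charged, so I assume that doubling G doubles it; theta then gives 70.0% of Q, and on that assumption I choose theta.
- The forecast names the same change, theta, but gives 35% before it and 55% after it, both lower than my numbers, and it argues that “Doubling G doubles D and the rate throughout”.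

- This flask holds 43.2% of Q at 20 h, the best change is theta, which gives 71.5%, and J stands at 10.6% beside the Q.

    D ⇌ G, rate k1*([D] - [G]/K1) per volume of the first phase (partition coefficient = 2.90, kL = 0.0796 h⁻¹)
    X + D → Q (k = 33.8 M⁻¹ h⁻¹)
    D → Z (k = 0.101 h⁻¹)
    Q ⇌ J (K = 0.325, k = 0.0525 h⁻¹)
    X ⇌ L (K = 0.700, k = 0.364 h⁻¹)

- Over 20 h in this flask the turning constant reads 0.0283 h⁻¹, lower than the value from Friday's last reading. I carry it to the neighbour charged with 0.22 M of X, dividing it by the ratio of charges, 2.44, and that gives 20.7% of Q. That neighbour holds 19.8% of Q.

The readings are simulated for substances that don't exist.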